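The slowness of these flasks lies in their tails: amber gains 2 percentage points of product between 4.00 min and 5.00 min, and it stands at 40.2%, just beneath the 45.0% that its reagent charge over its substrate charge gives.

| setting | amber | ochre | red | Sunday's | Friday's |
|---|---|---|---|---|---|
| substrate | 0.0010 M | 0.0010 M | 0.0010 M | 0.0010 M | 0.0010 M |
| reagent | 0.45 mM | 0.68 mM | 0.90 mM | 0.900 mM | 0.900 mM |
| free catalyst | 1 µM | 1 µM | 0.50 µM | 1.0 µM | 1.0 µM |
| temperature | 98 °C | 114 °C | 98 °C | 100 °C | 110 °C |
| remark | run made earlier | run made earlier | run made earlier |  |  |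
| time |  |  |  | 8.0 min | 8.0 min |

| run | time / min | product / % | substrate / % | catalyst intermediate B / % |
|---|---|---|---|---|
| amber | 1.33 | 26.0 | 42.9 | 0 |
| amber | 2.50 | 33.9 | 38.0 | 0 |
| amber | 4.00 | 38.2 | 36.1 | 0 |
| amber | 5.00 | 40.2 | 34.6 | 0 |
| ochre | 0.200 | 10.5 | 61.2 | 0.2 |
| ochre | 0.417 | 17.5 | 54.1 | 0 |
| ochre | 1.00 | 30.3 | 45.3 | 0 |
| ochre | 2.50 | 46.7 | 35.5 | 0 |
| red | 0.667 | 18.7 | 53.2 | 0.1 |
| red | 1.50 | 30.7 | 39.5 | 0 |
| red | 3.00 | 42.8 | 32.5 | 0 |
| red | 5.00 | 53.6 | 26.9 | 0 |

(readings scatter by 0.3 percentage points)

- the numbers in the tables scatter by 0.3 percentage points (one standard deviation)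
- a reading of substrate is of its free form alone

1. which of these there is most of at the end, counted by the substrate in it, Sunday's (product / substrate / catalyst intermediate B)
2. which of these there is most of at the end, counted by the substrate in it, Friday's (product / substrate / catalyst intermediate B)
3. the largest of these amounts at the end, in percent of the substrate charged, Sunday's
4. the largest of these amounts at the end, in percent of the substrate charged, Friday's

Reagent is the limiting reagent in Sunday's and Friday's, charged less than substrate, and their ratio is 90.0%. This product ceiling, reagent charged over substrate charged, is the level product can reach when one reagent goes into each product.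

How near product comes to it at 8.0 min is my own reckoning. It takes the rate as catalyst times substrate times reagent and treats the two charges as nearly equal; on that assumption the reciprocal of r, the share of reagent left, climbs in a straight line with catalyst times time. Here τ is the time for r to fall to half at 1.0 µM of catalyst. Red has the same ceiling at 0.50 µM of catalyst:

r, red, at 5.00 min: 0.404

red's time counted at 1.0 µM of catalyst: 2.50 min

τ: 1.70 min

r, Sunday's, at 8.0 min: 0.175

product, Sunday's: 74.2%

That puts product ahead of everything else holding substrate.

The weak link is temperature, since red ran at 98 °C. Ochre, at 114 °C with a ceiling of 68.0%, had the same counted time as red. The law for unequal charges, the logarithm of substrate share over reagent share, makes ochre 1.21 times as fast as red. Applied whole to Friday's, that factor gives an estimate of 76.6%.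

The forecast says product for Sunday's at 76% and product for Friday's at 77%, on the ground that “The rate constant barely changes with temperature”. For Sunday's it stands 1.8 points above my reckoning.

Sunday's gives product at 74.5% and Friday's product at 75.2%, so the forecast holds, and the 10.0 K between the flasks is worth 0.70 points of product. Friday's has reached 83.6% of its ceiling. Left until 80.0 min, it stands at 89.7%, with reagent at 0.272% of its charge.

    catalyst intermediate B ⇌ free catalyst + product (K = 7.93 × 10⁻⁴ M, k = 2720 s⁻¹, Ea = 73.0 kJ mol⁻¹, ΔH = −8.00 kJ mol⁻¹)
    substrate ⇌ dormant form (K = 0.680, k = 0.0190 s⁻¹, Ea = 105 kJ mol⁻¹, ΔH = −24.0 kJ mol⁻¹)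
    substrate + catalyst intermediate A → catalyst intermediate B (k = 57800 M⁻¹ s⁻¹, Ea = 29.0 kJ mol⁻¹)
    reagent + free catalyst ⇌ catalyst intermediate A (K = 452 M⁻¹, k = 3.30 × 10⁵ M⁻¹ s⁻¹, Ea = 29.0 kJ mol⁻¹, ΔH = −32.0 kJ mol⁻¹)
    (constants at 100 °C)

With 0.0025 M of substrate and Friday's other charges, the ceiling falls to 36.0%. That flask gives 35.9% of product at 8.00 min, with reagent run out at 0.218% of its charge and substrate, at 41.2%, more than product.

The readings were generated by integration with constants of no real substance.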